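**Strategy.** Ring A (C1–C2–C3–C4–C5–C10) is traced back to the cyclopentanone ring (C1–C2–C3–C5–C10) of a cis-hydrindanone, so that C4 is the only atom to be inserted. The key step is a Lewis-acid semipinacol rearrangement of a 2,3-epoxy alcohol: the tertiary C3 carbinol carries a 2-(hydroxymethyl)oxiranyl group, C5 shifts from C3 to the oxirane carbon, and one operation delivers the six-membered ring, the C3 carbonyl and the quaternary C4 with both hydroxymethyl groups. It exploits that C4 bears two identical CH2OH arms (the oxirane configuration is irrelevant) and that C5, epimerisable beside the C3 ketone, migrates with retention. The hydrindanone comes from 5-methoxy-1-indanone by transfer hydrogenation, Birch reduction and conjugate methylation–alkylation.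

Key step: step 10

Remark: atoms are numbered as in labdanes (ring A: C1–C5 and C10; ring B: C5–C10; C17 exocyclic methylene; C18/C19 hydroxymethyl carbons; C11–C16 side chain and butenolide); the C3 epimers of 15 and 16 and the oxirane epimers of 16 need not be separated, because both stereocentres vanish in step 10.

**Route**

Step 1
Reactants: 1 5-methoxy-2,3-dihydro-1H-inden-1-one
Product: 2 (R)-5-methoxy-2,3-dihydro-1H-inden-1-ol
Conditions: RuCl[(R,R)-TsDPEN](p-cymene) (1 mol %), HCO2H/Et3N (5:2), CH2Cl2, 30 °C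
Reagents that add atoms: none
Why: Noyori asymmetric transfer hydrogenation of an aryl alkyl ketone, in which the (R,R)-diamine ligand differentiates the aryl and methylene flanks and should give the (R)-carbinol at C3, a temporary stereocentre that later relays the absolute configuration to C5, C10 and C9.

Step 2
Reactants: 2 (R)-5-methoxy-2,3-dihydro-1H-inden-1-ol
Product: 5 (1R,7aR)-1-hydroxy-1,2,3,6,7,7a-hexahydro-5H-inden-5-one, via dienol ether 3 (not isolated), via β,γ-enone 4 (not isolated)
Conditions: n-BuLi (1 equiv), THF, −78 °C; Li, NH3(l), t-BuOH, −78 to −33 °C; NH4Cl; (CO2H)2 (cat.), THF/H2O, 0 °C; then K2CO3 (cat.), MeOH, 0 °C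
Reagents that add atoms: water, O
Why: Birch reduction of the anisole ring (the pre-formed lithium alkoxide should resist benzylic C–O cleavage), enol ether hydrolysis and base-mediated conjugation of the β,γ-enone should give the hexahydroindenone, whose new C5 stereocentre equilibrates through the dienolate to the isomer with C6 trans to the C3 hydroxyl (H-5 cis to OH).

Step 3
Reactants: 5 (1R,7aR)-1-hydroxy-1,2,3,6,7,7a-hexahydro-5H-inden-5-one
Product: 6 (1R,7aR)-1-[(tert-butyldimethylsilyl)oxy]-1,2,3,6,7,7a-hexahydro-5H-inden-5-one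
Conditions: TBSCl, imidazole, DMF, 0 °C to rt
Reagents that add atoms: tert-butyldimethylsilyl chloride, C[Si](C)(Cl)C(C)(C)C
Why: silyl ether formation masks the secondary alcohol for the organometallic steps without touching a stereocentre.

Step 4
Reactants: 6 (1R,7aR)-1-[(tert-butyldimethylsilyl)oxy]-1,2,3,6,7,7a-hexahydro-5H-inden-5-one; 7 tert-butyl bromoacetate
Product: 9 tert-butyl 2-[(1R,3aR,4S,7aR)-1-[(tert-butyldimethylsilyl)oxy]-3a-methyl-5-oxooctahydro-1H-inden-4-yl]acetate, via lithium enolate 8 (not isolated)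
Conditions: Me2CuLi (from MeLi, CuI), Et2O, −78 to 0 °C; then 7, DMPU, −40 to 0 °C
Reagents that add atoms: lithium dimethylcuprate, [Li+].C[Cu-]C
Why: tandem conjugate addition–enolate alkylation, in which the cuprate should place the methyl group at C10 on the face of H-5 (stereoelectronically preferred axial attack giving the cis-fused hydrindanone) and the regiospecific C8 enolate is alkylated at C9 from the convex face, anti to the cyclopentane ring, so that C11 ends cis to the angular methyl.

Step 5
Reactants: 9 tert-butyl 2-[(1R,3aR,4S,7aR)-1-[(tert-butyldimethylsilyl)oxy]-3a-methyl-5-oxooctahydro-1H-inden-4-yl]acetate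
Product: 10 tert-butyl 2-[(1R,3aS,4R,7aR)-1-[(tert-butyldimethylsilyl)oxy]-3a-methyl-5-methylideneoctahydro-1H-inden-4-yl]acetate
Conditions: Cp2TiMe2, toluene, 65 °C, dark
Reagents that add atoms: dimethyltitanocene, C[Ti](C)(C1C=CC=C1)C1C=CC=C1
Why: Petasis methylenation converts the hindered, epimerisable C8 ketone into the exocyclic methylene under non-basic conditions that should leave C9 and the tert-butyl ester untouched.

Step 6
Reactants: 10 tert-butyl 2-[(1R,3aS,4R,7aR)-1-[(tert-butyldimethylsilyl)oxy]-3a-methyl-5-methylideneoctahydro-1H-inden-4-yl]acetate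
Product: 11 tert-butyl 2-[(1R,3aS,4R,7aR)-1-hydroxy-3a-methyl-5-methylideneoctahydro-1H-inden-4-yl]acetate
Conditions: TBAF, THF, rt
Reagents that add atoms: none
Why: fluoride-mediated desilylation frees the C3 alcohol without affecting any stereocentre.

Step 7
Reactants: 11 tert-butyl 2-[(1R,3aS,4R,7aR)-1-hydroxy-3a-methyl-5-methylideneoctahydro-1H-inden-4-yl]acetate
Product: 12 tert-butyl 2-[(3aS,4R,7aR)-3a-methyl-5-methylidene-1-oxooctahydro-1H-inden-4-yl]acetate
Conditions: Dess–Martin periodinane, CH2Cl2, 0 °C to rt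
Reagents that add atoms: none
Why: Dess–Martin oxidation gives the cyclopentanone, in which C5 is α to the carbonyl and already sits in the thermodynamically favoured cis ring fusion (angular methyl cis to H-5).

Step 8
Reactants: 12 tert-butyl 2-[(3aS,4R,7aR)-3a-methyl-5-methylidene-1-oxooctahydro-1H-inden-4-yl]acetate; 13 2-bromoprop-2-en-1-ol
Product: 15 tert-butyl 2-[(1S,3aS,4R,7aR)-1-hydroxy-1-(3-hydroxyprop-1-en-2-yl)-3a-methyl-5-methylideneoctahydro-1H-inden-4-yl]acetate, via dilithio reagent 14 (not isolated)
Conditions: 13, t-BuLi (3 equiv), Et2O, −78 to 0 °C; CeCl3, THF, −78 °C; then 12; NH4Cl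
Reagents that add atoms: none
Why: bromine–lithium exchange on the lithium alkoxide of 13 gives a 2-lithioallyl alkoxide whose cerium derivative should add 1,2 to the enolisable cyclopentanone rather than to the tert-butyl ester, from the convex face (organocerium carbonyl addition); the new C3 carbinol centre is destroyed in step 10.

Step 9
Reactants: 15 tert-butyl 2-[(1S,3aS,4R,7aR)-1-hydroxy-1-(3-hydroxyprop-1-en-2-yl)-3a-methyl-5-methylideneoctahydro-1H-inden-4-yl]acetate
Product: 16 tert-butyl 2-[(1S,3aS,4R,7aR)-1-hydroxy-1-[2-(hydroxymethyl)oxiran-2-yl]-3a-methyl-5-methylideneoctahydro-1H-inden-4-yl]acetate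
Conditions: VO(acac)2 (5 mol %), t-BuOOH, CH2Cl2, 0 °C
Reagents that add atoms: tert-butyl hydroperoxide, CC(C)(C)OO
Why: hydroxyl-directed vanadium-catalysed epoxidation should select the 1,1-disubstituted alkene flanked by two allylic hydroxyls over the isolated exocyclic methylene; the oxirane configuration is immaterial.

Step 10
Reactants: 16 tert-butyl 2-[(1S,3aS,4R,7aR)-1-hydroxy-1-[2-(hydroxymethyl)oxiran-2-yl]-3a-methyl-5-methylideneoctahydro-1H-inden-4-yl]acetate
Product: 17 tert-butyl 2-[(1R,4aR,8aS)-5,5-bis(hydroxymethyl)-8a-methyl-2-methylidene-6-oxodecahydronaphthalen-1-yl]acetate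
Conditions: BF3·OEt2 (0.3 equiv), CH2Cl2, −78 to −40 °C
Reagents that add atoms: none
Why: BF3 coordinates the oxirane oxygen, the C4–O bond at the tertiary oxirane carbon ionises, and the C3–C5 ring bond, aligned anti to it, shifts to C4 while the C3 hydroxyl becomes the carbonyl (semipinacol rearrangement of a 2,3-epoxy alcohol, the closest known type being the Lewis-acid ring enlargement of 1-oxiranylcycloalkanols to 2-(hydroxymethyl)cycloalkanones). No ring is closed by cyclisation: ring A arises by one-carbon expansion of the cyclopentane through the 1,2-shift. No new stereocentre is formed, since C4 carries two identical hydroxymethyl groups and the carbinol carbon becomes sp2; C5 migrates with retention, so the cis ring fusion of 12 is carried over and fixed. The step needs opening at the tertiary oxirane carbon and migration of C5 rather than C2; the first follows from cation stability at C4, the second from the higher migratory aptitude of the more substituted ring-fusion carbon, which free rotation about C3–C4 can place anti to the leaving oxygen.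

Step 11
Reactants: 17 tert-butyl 2-[(1R,4aR,8aS)-5,5-bis(hydroxymethyl)-8a-methyl-2-methylidene-6-oxodecahydronaphthalen-1-yl]acetate
Product: 18 acetonide of 17 (the two hydroxymethyl groups as a 2,2-dimethyl-1,3-dioxane spiro-fused at C4)
Conditions: 2,2-dimethoxypropane, PPTS (cat.), CH2Cl2, rt
Reagents that add atoms: 2,2-dimethoxypropane, COC(C)(C)OC
Why: transacetalisation protects the 1,3-diol and should shut off the retro-aldol pathway of the β-hydroxy ketone.

Step 12
Reactants: 18 acetonide of 17
Product: 19 (3R)-alcohol from 18 (hydroxyl cis to H-5 and to the angular methyl; acetonide and tert-butyl ester retained)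
Conditions: (S)-2-methyl-CBS-oxazaborolidine (20 mol %), BH3·SMe2, THF, −20 °C
Reagents that add atoms: none
Why: Corey–Bakshi–Shibata reduction, in which the catalyst distinguishes the quaternary C4 flank from the C2 methylene, should deliver hydride to the face that gives the (3R)-alcohol (reagent control), borane leaving the tert-butyl ester intact at this temperature.

Step 13
Reactants: 19 (3R)-alcohol from 18
Product: 20 diol with the C12 primary alcohol (tert-butyl ester of 19 reduced)
Conditions: LiAlH4, THF, 0 °C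
Reagents that add atoms: none
Why: hydride reduction of the ester gives the primary alcohol; no stereocentre is affected.

Step 14
Reactants: 20 diol with the C12 primary alcohol
Product: 21 C12 iodide of 20
Conditions: I2, PPh3, imidazole, CH2Cl2, 0 °C
Reagents that add atoms: iodine, II
Why: Appel-type iodination should occur only at the unhindered primary C12 hydroxyl, the secondary C3 hydroxyl beside the quaternary centre being far slower in this SN2 process.

Step 15
Reactants: 22 3-bromodihydrofuran-2(3H)-one; 23 benzenethiol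
Product: 24 3-(phenylsulfanyl)dihydrofuran-2(3H)-one
Conditions: Et3N, CH2Cl2, 0 °C to rt
Reagents that add atoms: none
Why: SN2 displacement of the α-bromide by thiolate gives the α-sulfanyl lactone that serves as a butenolide α-anion equivalent.

Step 16
Reactants: 21 C12 iodide of 20; 24 3-(phenylsulfanyl)dihydrofuran-2(3H)-one
Product: 26 3-(phenylsulfanyl)lactone alkylated at its α-carbon (C13) with the C12 chain of 21 (mixture at C13), via lithium enolate 25 (not isolated)
Conditions: 24 (2.5 equiv), LiN(i-Pr)2 (2.5 equiv), THF/DMPU, −78 °C; then 21, −78 to 0 °C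
Reagents that add atoms: none
Why: alkylation of the sulfur-stabilised lactone enolate with the primary iodide forms the C12–C13 bond, the excess enolate absorbing the free C3 hydroxyl; the C13 stereocentre is removed in step 17.

Step 17
Reactants: 26 3-(phenylsulfanyl)lactone alkylated at C13
Product: 28 acetonide of the target, via sulfoxide 27 (not isolated)
Conditions: mCPBA (1.0 equiv), CH2Cl2, −78 °C; then toluene, 110 °C
Reagents that add atoms: none
Why: chemoselective sulfide oxidation followed by thermal syn-elimination of the sulfoxide should give the endocyclic C13=C14 butenolide, as is usual for α-alkyl-α-sulfinyl γ-lactones.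

Step 18
Reactants: 28 acetonide of the target
Product: 29 3-{2-[(1R,4aR,6R,8aS)-6-hydroxy-5,5-bis(hydroxymethyl)-8a-methyl-2-methylidenedecahydronaphthalen-1-yl]ethyl}furan-2(5H)-one
Conditions: AcOH/H2O (4:1), 40 °C
Reagents that add atoms: none
Why: mild acid hydrolysis of the acetonide releases the two hydroxymethyl groups without touching the butenolide or the exocyclic alkene.

**Compound list**

1 | 5-methoxy-2,3-dihydro-1H-inden-1-one | COc1ccc2c(c1)CCC2=O | starting material
2 | (R)-5-methoxy-2,3-dihydro-1H-inden-1-ol | COc1ccc2c(c1)CC[C@H]2O | intermediate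
3 | (R)-5-methoxy-2,3,4,7-tetrahydro-1H-inden-1-ol (dienol ether) | COC1=CCC2=C(C1)CC[C@H]2O | intermediate
4 | (R)-1-hydroxy-1,2,3,4,6,7-hexahydro-5H-inden-5-one (β,γ-enone) | O=C1CCC2=C(C1)CC[C@H]2O | intermediate
5 | (1R,7aR)-1-hydroxy-1,2,3,6,7,7a-hexahydro-5H-inden-5-one | O=C1CC[C@H]2[C@H](O)CCC2=C1 | intermediate
6 | (1R,7aR)-1-[(tert-butyldimethylsilyl)oxy]-1,2,3,6,7,7a-hexahydro-5H-inden-5-one | O=C1CC[C@H]2[C@H](O[Si](C)(C)C(C)(C)C)CCC2=C1 | intermediate
7 | tert-butyl bromoacetate | BrCC(=O)OC(C)(C)C | starting material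
8 | lithium enolate (C8–OLi, C8=C9) of the conjugate adduct, angular methyl cis to H-5 | [Li]OC=1CC[C@H]2[C@H](O[Si](C)(C)C(C)(C)C)CC[C@@]2(C)C=1 | intermediate
9 | tert-butyl 2-[(1R,3aR,4S,7aR)-1-[(tert-butyldimethylsilyl)oxy]-3a-methyl-5-oxooctahydro-1H-inden-4-yl]acetate | O=C1CC[C@H]2[C@H](O[Si](C)(C)C(C)(C)C)CC[C@@]2(C)[C@@H]1CC(=O)OC(C)(C)C | intermediate
10 | tert-butyl 2-[(1R,3aS,4R,7aR)-1-[(tert-butyldimethylsilyl)oxy]-3a-methyl-5-methylideneoctahydro-1H-inden-4-yl]acetate | C=C1CC[C@H]2[C@H](O[Si](C)(C)C(C)(C)C)CC[C@@]2(C)[C@@H]1CC(=O)OC(C)(C)C | intermediate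
11 | tert-butyl 2-[(1R,3aS,4R,7aR)-1-hydroxy-3a-methyl-5-methylideneoctahydro-1H-inden-4-yl]acetate | C=C1CC[C@H]2[C@H](O)CC[C@@]2(C)[C@@H]1CC(=O)OC(C)(C)C | intermediate
12 | tert-butyl 2-[(3aS,4R,7aR)-3a-methyl-5-methylidene-1-oxooctahydro-1H-inden-4-yl]acetate | C=C1CC[C@H]2C(=O)CC[C@@]2(C)[C@@H]1CC(=O)OC(C)(C)C | intermediate
13 | 2-bromoprop-2-en-1-ol | OCC(Br)=C | starting material
14 | lithium 2-lithioprop-2-en-1-olate | [Li]OCC([Li])=C | intermediate
15 | tert-butyl 2-[(1S,3aS,4R,7aR)-1-hydroxy-1-(3-hydroxyprop-1-en-2-yl)-3a-methyl-5-methylideneoctahydro-1H-inden-4-yl]acetate | C=C1CC[C@H]2[C@](O)(C(=C)CO)CC[C@@]2(C)[C@@H]1CC(=O)OC(C)(C)C | intermediate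
16 | tert-butyl 2-[(1S,3aS,4R,7aR)-1-hydroxy-1-[2-(hydroxymethyl)oxiran-2-yl]-3a-methyl-5-methylideneoctahydro-1H-inden-4-yl]acetate (both oxirane epimers) | C=C1CC[C@H]2[C@](O)(C3(CO)CO3)CC[C@@]2(C)[C@@H]1CC(=O)OC(C)(C)C | intermediate
17 | tert-butyl 2-[(1R,4aR,8aS)-5,5-bis(hydroxymethyl)-8a-methyl-2-methylidene-6-oxodecahydronaphthalen-1-yl]acetate | C=C1CC[C@H]2C(CO)(CO)C(=O)CC[C@@]2(C)[C@@H]1CC(=O)OC(C)(C)C | intermediate
18 | acetonide of 17 (2,2-dimethyl-1,3-dioxane spiro-fused at C4) | C=C1CC[C@H]2C3(COC(C)(C)OC3)C(=O)CC[C@@]2(C)[C@@H]1CC(=O)OC(C)(C)C | intermediate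
19 | (3R)-alcohol from 18 | C=C1CC[C@H]2C3(COC(C)(C)OC3)[C@H](O)CC[C@@]2(C)[C@@H]1CC(=O)OC(C)(C)C | intermediate
20 | diol with the C12 primary alcohol | C=C1CC[C@H]2C3(COC(C)(C)OC3)[C@H](O)CC[C@@]2(C)[C@@H]1CCO | intermediate
21 | C12 iodide of 20 | C=C1CC[C@H]2C3(COC(C)(C)OC3)[C@H](O)CC[C@@]2(C)[C@@H]1CCI | intermediate
22 | 3-bromodihydrofuran-2(3H)-one | O=C1OCCC1Br | starting material
23 | benzenethiol | Sc1ccccc1 | starting material
24 | 3-(phenylsulfanyl)dihydrofuran-2(3H)-one | O=C1OCCC1Sc1ccccc1 | intermediate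
25 | lithium enolate of 24 | [Li]OC1=C(Sc2ccccc2)CCO1 | intermediate
26 | 3-(phenylsulfanyl)lactone alkylated at C13 with the C12 chain (mixture at C13) | C=C1CC[C@H]2C3(COC(C)(C)OC3)[C@H](O)CC[C@@]2(C)[C@@H]1CCC1(Sc2ccccc2)CCOC1=O | intermediate
27 | sulfoxide of 26 | C=C1CC[C@H]2C3(COC(C)(C)OC3)[C@H](O)CC[C@@]2(C)[C@@H]1CCC1(S(=O)c2ccccc2)CCOC1=O | intermediate
28 | acetonide of the target | C=C1CC[C@H]2C3(COC(C)(C)OC3)[C@H](O)CC[C@@]2(C)[C@@H]1CCC1=CCOC1=O | intermediate
29 | 3-{2-[(1R,4aR,6R,8aS)-6-hydroxy-5,5-bis(hydroxymethyl)-8a-methyl-2-methylidenedecahydronaphthalen-1-yl]ethyl}furan-2(5H)-one | C=C1CC[C@H]2C(CO)(CO)[C@H](O)CC[C@@]2(C)[C@@H]1CCC1=CCOC1=O | target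

**Step count and risks**

Total step count: 18. Longest linear sequence: 17 steps (steps 1–14 and 16–18).

Three steps most likely to fail:

1. Step 10. The C2 methylene may shift in competition with the more hindered C5, or the Lewis acid may open the oxirane of the free diol without a 1,2-shift. The fallback sets out from 1 and comes back at 19: the ring enlargement is moved to the aromatic stage, where the migrating carbon is the aryl carbon C5. Addition of 14 (CeCl3) to 1 gives the indanyl diol F1, VO(acac)2/t-BuOOH gives the oxirane F2, and BF3·OEt2 triggers the aryl 1,2-shift to the bis(hydroxymethyl)tetralone F3. Acetonide formation gives the ketone F4, (S)-CBS reduction the (R)-alcohol F5, and silylation the silyl ether F6. Birch reduction, enol ether hydrolysis and base-mediated conjugation give the enone F7; the C5 epimer with H-5 cis to the silyloxy group is separated and the other re-equilibrated. Me2CuLi followed by 7 gives the keto ester F8, Cp2TiMe2 the methylidene ester F9, and TBAF returns to 19. The Birch substrate of this sequence carries no benzylic oxygen.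

2. Step 4. C-alkylation of the hindered enolate next to the new quaternary carbon may be slow, so that proton transfer erodes regio- and facial control. The fallback sets out from 6 and comes back at 9: the cuprate adduct is trapped with Me3SiCl as the silyl enol ether F10, which is alkylated under ZnBr2 catalysis with tert-butyl chloro(phenylsulfanyl)acetate, a thionium electrophile that reacts at hindered enol ethers, to give the sulfide F11; radical desulfurisation (Bu3SnH, AIBN) returns to 9.

3. Step 12. The facial bias of the cis-decalin may override the catalyst (mismatched pairing) and give the C3 epimer. The fallback sets out from 18 and comes back at 19: enzymatic reduction with a ketoreductase selected for the (R)-alcohol and a glucose dehydrogenase/NADP cofactor cycle; no new compound is formed (F0).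

**Further compounds**

F1 | step 10 | 1-(3-hydroxyprop-1-en-2-yl)-5-methoxy-2,3-dihydro-1H-inden-1-ol (racemic) | COc1ccc2c(c1)CCC2(O)C(=C)CO
F2 | step 10 | 1-[2-(hydroxymethyl)oxiran-2-yl]-5-methoxy-2,3-dihydro-1H-inden-1-ol (mixture of isomers) | COc1ccc2c(c1)CCC2(O)C1(CO)CO1
F3 | step 10 | 1,1-bis(hydroxymethyl)-6-methoxy-3,4-dihydronaphthalen-2(1H)-one | COc1ccc2c(c1)CCC(=O)C2(CO)CO
F4 | step 10 | acetonide of F3 (2,2-dimethyl-1,3-dioxane spiro-fused at C4) | COc1ccc2c(c1)CCC(=O)C21COC(C)(C)OC1
F5 | step 10 | (R)-alcohol from F4 | COc1ccc2c(c1)CC[C@@H](O)C21COC(C)(C)OC1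
F6 | step 10 | tert-butyldimethylsilyl ether of F5 | COc1ccc2c(c1)CC[C@@H](O[Si](C)(C)C(C)(C)C)C21COC(C)(C)OC1
F7 | step 10 | octalone from F6 (C8 ketone, C9=C10, H-5 cis to the C3 silyloxy group) | O=C1CC[C@H]2C3(COC(C)(C)OC3)[C@H](O[Si](C)(C)C(C)(C)C)CCC2=C1
F8 | step 10 | cis-decalone keto ester from F7 (C10 methyl, C9 tert-butoxycarbonylmethyl) | O=C1CC[C@H]2C3(COC(C)(C)OC3)[C@H](O[Si](C)(C)C(C)(C)C)CC[C@@]2(C)[C@@H]1CC(=O)OC(C)(C)C
F9 | step 10 | C8-methylidene ester from F8 (silyl ether of 19) | C=C1CC[C@H]2C3(COC(C)(C)OC3)[C@H](O[Si](C)(C)C(C)(C)C)CC[C@@]2(C)[C@@H]1CC(=O)OC(C)(C)C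
F10 | step 4 | trimethylsilyl enol ether (C8–OSiMe3, C8=C9) of the conjugate adduct of 6 | C[Si](C)(C)OC=1CC[C@H]2[C@H](O[Si](C)(C)C(C)(C)C)CC[C@@]2(C)C=1
F11 | step 4 | tert-butyl 2-(phenylsulfanyl) analogue of 9 (sulfide at C11, mixture) | O=C1CC[C@H]2[C@H](O[Si](C)(C)C(C)(C)C)CC[C@@]2(C)[C@@H]1C(Sc1ccccc1)C(=O)OC(C)(C)C
F0 | step 12 | none | none
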